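It is tempting to read these percentages as one pseudo-first-order decay, with a single rate constant for the electrophile, but the two runs differ in their charge of electrophile and the loss slows in each.

| setting | west | north-east | flask |
|---|---|---|---|
| electrophile | 0.055 M (fed, over 1.0 min) | 0.037 M (fed, over 1.0 min) | 0.055 M (fed, over 1.0 min) |
| protonated nucleophile | 0.055 M | 0.055 M | 0.0550 M |
| gas | 4.2 mM (held) | 4.2 mM (held) | 4.2 mM (held) |
| remark | the very flask that is asked about, followed so far | run made earlier |  |
| time |  |  | 10 min |

- west (time / min: electrophile / %, product / %): 0.833: 81.2, 2.1; 1.50: 94.9, 5.2; 2.50: 93.0, 7.0; 3.00: 91.9, 8.4; 4.00: 89.9, 10.6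
- north-east (time / min: electrophile / %, product / %): 0.500: 49.2, 0.9; 1.00: 96.9, 3.6; 2.00: 93.5, 7.3; 4.00: 88.3, 11.6; 8.00: 81.0, 19.0

(standard deviation of a reading: 0.3 percentage points)

- part of the electrophile that has reacted at 10 min
- share of the unused nucleophile that is free and not bound as protonated nucleophile, at 10 min

- at the start none of free base is dissolved
- candidate steps: free base <-> dormant form; gas <-> free base; acid set free + free base <-> salt of the base; nucleophile + acid set free <-> protonated nucleophile; electrophile + nucleophile -> acid set free + product
- percentages count the whole charge, also what has not yet gone in
- the earlier runs do not show how much of nucleophile is bound; that part of a forecast is a guess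

At 4.00 min, north-east shows the higher percentage of product, yet west holds more product in concentration, 5.83 mM against 4.29 mM. Suppose acid set free grows with the product and free nucleophile falls in inverse proportion to it. Then the square of the product concentration climbs evenly, in step with the electrophile present.

West between 2.50 min and 4.00 min gives 0.254 mM min⁻¹ for the brake number, the climb per minute of that square divided by the electrophile present. North-east between 4.00 min and 8.00 min gives 0.247 mM min⁻¹, the same within the scatter. So one number serves both runs, and a percent of the charge is more product in west than in north-east.

West's electrophile still reads 89.9% at 4.00 min, and we first hold it there and carry west to 10 min, which gives 19.0% reacted. Correcting to the mean electrophile over that stretch gives 18.7%. That is our reckoning, and it is lower than the forecast.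

The forecast says 19.5% (17.5% to 21.5%) and, for the free share, 1.5% (0.4% to 7%). Its ground is that “Each product frees acid, which ties up a second nucleophile”.

The flask gives 18.2% reacted and 1.03% free, within the forecast's ranges and 0.50 percentage points under our reckoning.

    free base ⇌ dormant form (K = 39.0, k = 0.00938 s⁻¹)
    gas ⇌ free base, rate k2*(csat - [free base]) (kL = 0.0525 s⁻¹)
    acid set free + free base ⇌ salt of the base (K = 4.40 × 10⁶ M⁻¹, k = 0.453 M⁻¹ s⁻¹)
    nucleophile + acid set free ⇌ protonated nucleophile, settled at all times (K = 7960 M⁻¹)
    electrophile + nucleophile → acid set free + product (k = 0.497 M⁻¹ s⁻¹)

The neighbour is the same flask with 0.093 M of electrophile. We scale west's square at 4.00 min with the charge, then add 0.254 mM min⁻¹ times the electrophile, held as in our first step at west's reading of 89.9% of the charge, over 6.00 min. This gives 14.6% reacted, and the neighbour flask stands at 14.1%.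

The numbers in the tables were computed for substances that don't exist.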